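**Retrosynthetic overview**
1. Chain locants: C1′ is the aryl ketone carbon, C3′ the stereocentre, C7′ the ring-alkene carbon bearing CH2O, and C12′ the CH2O carrying the coumarate.
2. Target ⇒ one acid step removes two MOM ethers and the t-Bu ester ⇒ Mitsunobu esterification of C12′-OH with unprotected p-coumaric acid ⇒ oxepine alcohol.
3. The oxepine is the only ring made (both arenes are bought). Oxepine ⇒ catalytic enantioselective 7-exo-trig oxa-Michael addition of C7′-CH2OH to C3′ of an acyclic (E)-aroylacrylate diol, which copies the proposed closure of the seco farnesyl-hydroquinone acid.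
4. Aroylacrylate ⇒ ester enolate plus aryl glyoxal (aldol, then E1cB). Ester ⇒ Negishi coupling of a (Z)-alkenyl iodide with a zinc butanoate.
5. (Z)-Alkenyl iodide ⇒ anti-carbomagnesiation of propargyl alcohol with homoprenyl Grignard reagent, then I2. C12′-OH comes from SeO2 allylic oxidation.

The squaramide has to direct attack to the Re face of C3′, which gives (R). The pseudo-enantiomer that does so, quinine- or quinidine-derived, is chosen by trial.

**Step 1**
Reactants: 1 5-bromo-2-methylpent-2-ene; 2 prop-2-yn-1-ol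
Product: 5 (Z)-3-iodo-2-(4-methylpent-3-en-1-yl)prop-2-en-1-ol, via homoprenylmagnesium bromide 3 (not isolated), via oxamagnesacyclopentene chelate 4 (not isolated)
Conditions: Mg, THF, reflux; 2 (0.4 equiv), CuI (10 mol %), THF–Et2O, −10 °C to rt; I2, −40 to 0 °C; aq NH4Cl
Reagents that add atoms: iodine, II
Why: Copper-catalysed anti-carbomagnesiation of a propargylic alkoxide (Duboudin type) puts the homoprenyl group on the internal alkyne carbon and magnesium on the terminal carbon inside a five-membered O–Mg chelate, so iodinolysis with retention gives only the isomer with iodine cis to CH2OH, which fixes the later ring-alkene geometry.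

**Step 2**
Reactants: 5 (Z)-3-iodo-2-(4-methylpent-3-en-1-yl)prop-2-en-1-ol
Product: 6 (2E,6Z)-6-(iodomethylidene)-2-methylhept-2-ene-1,7-diol
Conditions: SeO2 (0.3 equiv), t-BuOOH (3 equiv), salicylic acid (10 mol %), CH2Cl2, 0 °C to rt
Reagents that add atoms: tert-butyl hydroperoxide, CC(C)(C)OO; selenium dioxide (oxygen relay), O=[Se]=O
Why: Catalytic SeO2 allylic oxidation (ene reaction, then [2,3]-sigmatropic shift) attacks only the electron-rich gem-dimethyl alkene, not the iodoalkene, and gives the (E)-CH2OH as is the rule for this reaction.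

**Step 3**
Reactants: 6 (2E,6Z)-6-(iodomethylidene)-2-methylhept-2-ene-1,7-diol
Product: 7 (2E,6Z)-1,7-bis(tert-butyldimethylsilyloxy)-6-(iodomethylidene)-2-methylhept-2-ene
Conditions: TBSCl (2.4 equiv), imidazole, DMF, 0 °C to rt
Reagents that add atoms: tert-butyldimethylsilyl chloride, CC(C)(C)[Si](C)(C)Cl
Why: Standard silyl ether formation masks both primary allylic alcohols in one operation for the organozinc and enolate steps.

**Step 4**
Reactants: 7 (2E,6Z)-1,7-bis(tert-butyldimethylsilyloxy)-6-(iodomethylidene)-2-methylhept-2-ene; 8 tert-butyl 4-bromobutanoate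
Product: 10 tert-butyl (5Z,9E)-11-(tert-butyldimethylsilyloxy)-6-[(tert-butyldimethylsilyloxy)methyl]-10-methylundeca-5,9-dienoate, via alkylzinc bromide 9 (not isolated)
Conditions: 8, Zn dust, LiCl, THF, 45 °C; then 7, PdCl2(dppf) (3 mol %), THF, rt
Reagents that add atoms: none
Why: LiCl-assisted zinc insertion followed by Negishi sp3–sp2 cross-coupling proceeds with retention at the alkenyl iodide, so C5′ ends up cis to CH2OTBS, and the mild alkylzinc tolerates the tert-butyl ester.

**Step 5**
Reactants: 11 1-(2,5-dihydroxyphenyl)ethan-1-one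
Product: 12 1-[2,5-bis(methoxymethoxy)phenyl]ethan-1-one
Conditions: NaH (2.5 equiv), MOMCl (2.6 equiv), DMF, 0 °C to rt
Reagents that add atoms: chloromethyl methyl ether, COCCl
Why: Williamson-type O-alkylation of the bis-phenoxide blocks the ortho-phenol, which would otherwise close a chromanone on the later enone, with groups that fall in the same acid step as the tert-butyl ester.

**Step 6**
Reactants: 12 1-[2,5-bis(methoxymethoxy)phenyl]ethan-1-one
Product: 13 2-[2,5-bis(methoxymethoxy)phenyl]-2-oxoacetaldehyde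
Conditions: SeO2 (1.4 equiv), 1,4-dioxane–H2O (30:1), 85 °C; hydrate dried by toluene azeotrope
Reagents that add atoms: selenium dioxide, O=[Se]=O
Why: Riley oxidation of an aryl methyl ketone gives the aryl glyoxal, and aryl MOM ethers tolerate the only weakly acidic selenous acid medium.

**Step 7**
Reactants: 10 tert-butyl (5Z,9E)-11-(tert-butyldimethylsilyloxy)-6-[(tert-butyldimethylsilyloxy)methyl]-10-methylundeca-5,9-dienoate; 13 2-[2,5-bis(methoxymethoxy)phenyl]-2-oxoacetaldehyde
Product: 17 tert-butyl (2E,5Z,9E)-2-{2-[2,5-bis(methoxymethoxy)phenyl]-2-oxoethylidene}-11-(tert-butyldimethylsilyloxy)-6-[(tert-butyldimethylsilyloxy)methyl]-10-methylundeca-5,9-dienoate, via lithium enolate 14 (not isolated), via lithium aldolate 15 (not isolated), via mesylate 16 (not isolated)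
Conditions: LDA, THF, −78 °C; 13; MsCl, −78 to 0 °C; DBU, 0 °C to rt
Reagents that add atoms: none
Why: Directed aldol addition of the ester enolate to the far more electrophilic aldehyde carbonyl of the glyoxal, then mesylation and E1cB elimination in the same flask, gives the thermodynamically preferred mesaconate-type (E)-aroylacrylate, and the minor Z isomer is removed by chromatography.

**Step 8**
Reactants: 17 bis-TBS (E)-aroylacrylate from step 7
Product: 18 tert-butyl (2E,5Z,9E)-2-{2-[2,5-bis(methoxymethoxy)phenyl]-2-oxoethylidene}-11-hydroxy-6-(hydroxymethyl)-10-methylundeca-5,9-dienoate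
Conditions: HF·pyridine, pyridine, THF, 0 °C to rt
Reagents that add atoms: none
Why: Buffered acidic fluoride desilylation cleaves the two primary alkyl TBS ethers without touching the MOM ethers or the tert-butyl ester, and because it is non-basic it does not trigger an uncatalysed racemic ring closure.

**Step 9**
Reactants: 18 acyclic (E)-aroylacrylate diol
Product: 19 tert-butyl (2R)-2-{2-[2,5-bis(methoxymethoxy)phenyl]-2-oxoethyl}-6-[(3E)-5-hydroxy-4-methylpent-3-en-1-yl]-2,3,4,7-tetrahydrooxepine-2-carboxylate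
Conditions: N-[3,5-bis(trifluoromethyl)phenyl]squaramide of 9-amino-9-deoxy-epi-quinine or 9-amino-9-deoxy-epi-quinidine (10 mol %; pseudo-enantiomer chosen for the (R)-oxepine), toluene–CH2Cl2 (4:1), 0.02 M, 0 °C, stopped at full conversion
Reagents that add atoms: none
Why: Proposed new method: the squaramide N–H pair binds the aryl-ketone carbonyl of the doubly activated (E)-aroylacrylate while the quinuclidine nitrogen acts as general base on the C7′-CH2OH, which the (Z)-alkene holds next to C3′, so a 7-exo-trig oxa-Michael addition on the Re face of C3′ closes the oxepine and sets the (R)-configured tetrasubstituted carbon in one event (the C12′-OH would need an eleven-membered ring and stays free), the closest known reaction type being the bifunctional cinchona urea- or squaramide-catalysed intramolecular oxa-Michael cycloetherification of hydroxy enones to tetrahydrofurans, tetrahydropyrans and 2,2-disubstituted chromans.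

**Step 10**
Reactants: 19 (R)-oxepine alcohol; 20 (E)-3-(4-hydroxyphenyl)prop-2-enoic acid (p-coumaric acid)
Product: 21 tert-butyl (2R)-2-{2-[2,5-bis(methoxymethoxy)phenyl]-2-oxoethyl}-6-[(3E)-5-{[(2E)-3-(4-hydroxyphenyl)prop-2-enoyl]oxy}-4-methylpent-3-en-1-yl]-2,3,4,7-tetrahydrooxepine-2-carboxylate
Conditions: 20 (1.5 equiv), PPh3, DIAD, THF, 0 °C to rt
Reagents that add atoms: none
Why: Mitsunobu esterification activates the only free alcohol for SN2 displacement by the carboxylate, which as the far stronger acid reacts in preference to the unprotected phenol, and the stereocentre is not touched.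

**Step 11**
Reactants: 21 protected coumarate
Product: 22 (2R)-2-[2-(2,5-dihydroxyphenyl)-2-oxoethyl]-6-[(3E)-5-{[(2E)-3-(4-hydroxyphenyl)prop-2-enoyl]oxy}-4-methylpent-3-en-1-yl]-2,3,4,7-tetrahydrooxepine-2-carboxylic acid (target)
Conditions: TFA–CH2Cl2–H2O (10:30:1), 0 to 10 °C; toluene co-evaporation; reversed-phase chromatography (0.1 % HCO2H)
Reagents that add atoms: none
Why: Brønsted-acid solvolysis removes both MOM acetals and the tert-butyl ester (E1 loss of isobutene) in one operation, whereas the two allylic C–O bonds could ionise only to poorly stabilised primary/secondary allyl cations, and the non-basic medium avoids retro-oxa-Michael racemisation.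

**Compound list**
1 | 5-bromo-2-methylpent-2-ene | CC(C)=CCCBr | starting material
2 | prop-2-yn-1-ol | C#CCO | starting material
3 | (4-methylpent-3-en-1-yl)magnesium bromide | CC(C)=CCC[Mg]Br | intermediate
4 | 4-(4-methylpent-3-en-1-yl)-2,5-dihydro-1,2-oxamagnesole (O–Mg chelate) | CC(C)=CCCC1=C[Mg]OC1 | intermediate
5 | (Z)-3-iodo-2-(4-methylpent-3-en-1-yl)prop-2-en-1-ol | OC/C(CCC=C(C)C)=C\I | intermediate
6 | (2E,6Z)-6-(iodomethylidene)-2-methylhept-2-ene-1,7-diol | OC/C(CC/C=C(\C)CO)=C\I | intermediate
7 | (2E,6Z)-1,7-bis(tert-butyldimethylsilyloxy)-6-(iodomethylidene)-2-methylhept-2-ene | CC(C)(C)[Si](C)(C)OC/C(CC/C=C(\C)CO[Si](C)(C)C(C)(C)C)=C\I | intermediate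
8 | tert-butyl 4-bromobutanoate | CC(C)(C)OC(=O)CCCBr | starting material
9 | (4-tert-butoxy-4-oxobutyl)zinc bromide | CC(C)(C)OC(=O)CCC[Zn]Br | intermediate
10 | tert-butyl (5Z,9E)-11-(TBS-oxy)-6-[(TBS-oxy)methyl]-10-methylundeca-5,9-dienoate | CC(C)(C)OC(=O)CCC/C=C(\CO[Si](C)(C)C(C)(C)C)CC/C=C(\C)CO[Si](C)(C)C(C)(C)C | intermediate
11 | 1-(2,5-dihydroxyphenyl)ethan-1-one | CC(=O)c1cc(O)ccc1O | starting material
12 | 1-[2,5-bis(methoxymethoxy)phenyl]ethan-1-one | CC(=O)c1cc(OCOC)ccc1OCOC | intermediate
13 | 2-[2,5-bis(methoxymethoxy)phenyl]-2-oxoacetaldehyde | O=CC(=O)c1cc(OCOC)ccc1OCOC | intermediate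
14 | lithium enolate of 10 | [Li]OC(OC(C)(C)C)=CCC/C=C(\CO[Si](C)(C)C(C)(C)C)CC/C=C(\C)CO[Si](C)(C)C(C)(C)C | intermediate
15 | lithium aldolate (C2′-OLi, diastereomer mixture) | CC(C)(C)OC(=O)C(C(O[Li])C(=O)c1cc(OCOC)ccc1OCOC)CC/C=C(\CO[Si](C)(C)C(C)(C)C)CC/C=C(\C)CO[Si](C)(C)C(C)(C)C | intermediate
16 | C2′-mesylate (diastereomer mixture) | CC(C)(C)OC(=O)C(C(OS(C)(=O)=O)C(=O)c1cc(OCOC)ccc1OCOC)CC/C=C(\CO[Si](C)(C)C(C)(C)C)CC/C=C(\C)CO[Si](C)(C)C(C)(C)C | intermediate
17 | bis-TBS (2E,5Z,9E)-aroylacrylate tert-butyl ester | CC(C)(C)OC(=O)/C(CC/C=C(\CO[Si](C)(C)C(C)(C)C)CC/C=C(\C)CO[Si](C)(C)C(C)(C)C)=C/C(=O)c1cc(OCOC)ccc1OCOC | intermediate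
18 | (2E,5Z,9E)-aroylacrylate diol tert-butyl ester | CC(C)(C)OC(=O)/C(CC/C=C(\CO)CC/C=C(\C)CO)=C/C(=O)c1cc(OCOC)ccc1OCOC | intermediate
19 | (2R)-oxepine alcohol, bis-MOM, tert-butyl ester | C/C(=C\CCC1=CCC[C@@](CC(=O)c2cc(OCOC)ccc2OCOC)(C(=O)OC(C)(C)C)OC1)CO | intermediate
20 | (E)-3-(4-hydroxyphenyl)prop-2-enoic acid | OC(=O)/C=C/c1ccc(O)cc1 | starting material
21 | (2R)-oxepine p-coumarate, bis-MOM, tert-butyl ester | C/C(=C\CCC1=CCC[C@@](CC(=O)c2cc(OCOC)ccc2OCOC)(C(=O)OC(C)(C)C)OC1)COC(=O)/C=C/c1ccc(O)cc1 | intermediate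
22 | CNP0602535.1, (2R)-acid | C/C(=C\CCC1=CCC[C@@](CC(=O)c2cc(O)ccc2O)(C(=O)O)OC1)COC(=O)/C=C/c1ccc(O)cc1 | target

**Totals:** there are 11 steps in all, and the longest linear sequence is 9 steps (steps 1, 2, 3, 4, 7, 8, 9, 10, 11).

**Three steps most likely to fail**

*Step 9.* Three things can go wrong.
- A tertiary-amine base may be too weak for a seven-membered closure onto a fully substituted carbon.
- The addition may reverse and erode the ee.
- The base may deconjugate the enone.

The fallback sets out from 18. Catalytic DBU (10 mol %, CH2Cl2, rt) closes the ring without chiral control to the racemic oxepine ester F1. Preparative SFC on an amylose-type chiral phase then separates 19, where the route is rejoined, from the (S)-oxepine ester F2. F2 is returned to F1 by the same DBU treatment, which equilibrates it through retro-oxa-Michael opening to 18, so the material is recycled.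

*Step 7.* The glyoxal hydrate or its oligomers may quench the enolate, the enolate may partly add to the ketone carbonyl, and the α-mesyloxy ketone may decompose before elimination. The fallback sets out from 12 and 10 and replaces the aldol logic by alkylation and dehydrogenation.
- Treatment of 12 with LiHMDS and TMSCl (THF, −78 °C) gives the trimethylsilyl enol ether F3.
- NBS (THF, 0 °C) converts F3 to the phenacyl bromide F4.
- The enolate 14, made from 10 with LDA, is alkylated by F4 to the saturated γ-keto ester F5.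
- IBX (DMSO–toluene, 70 °C) dehydrogenates the ketone of F5 across C2′–C3′, which brings the route back at 17.

*Step 11.* TFA may ionise the allylic coumarate, and the released formaldehyde or tert-butyl cation may attack the phenols. The fallback sets out from 19 and reverses the end-game order.
- The same TFA treatment is applied to 19, before any coumarate is present, and gives the deprotected hydroxy acid F6.
- Separately, 20 is transvinylated with vinyl acetate (Pd(OAc)2 cat., KOH cat., THF, 40 °C) to vinyl p-coumarate F7.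
- Immobilised Candida antarctica lipase B (MTBE–2-methylbutan-2-ol, 40 °C) transfers the coumaroyl group from F7 to the unhindered primary C12′-OH of F6. The phenols and the hindered tertiary acid are left untouched, and the route arrives at 22.

**Further compounds**
F1 | step 9 | racemic tert-butyl 2-{2-[2,5-bis(methoxymethoxy)phenyl]-2-oxoethyl}-6-[(3E)-5-hydroxy-4-methylpent-3-en-1-yl]-2,3,4,7-tetrahydrooxepine-2-carboxylate | C/C(=C\CCC1=CCCC(CC(=O)c2cc(OCOC)ccc2OCOC)(C(=O)OC(C)(C)C)OC1)CO
F2 | step 9 | (2S)-enantiomer of 19 | C/C(=C\CCC1=CCC[C@](CC(=O)c2cc(OCOC)ccc2OCOC)(C(=O)OC(C)(C)C)OC1)CO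
F3 | step 7 | {1-[2,5-bis(methoxymethoxy)phenyl]ethenyl}oxy(trimethyl)silane | C=C(O[Si](C)(C)C)c1cc(OCOC)ccc1OCOC
F4 | step 7 | 2-bromo-1-[2,5-bis(methoxymethoxy)phenyl]ethan-1-one | BrCC(=O)c1cc(OCOC)ccc1OCOC
F5 | step 7 | tert-butyl (5Z,9E)-2-{2-[2,5-bis(methoxymethoxy)phenyl]-2-oxoethyl}-11-(TBS-oxy)-6-[(TBS-oxy)methyl]-10-methylundeca-5,9-dienoate (racemic at C2) | CC(C)(C)OC(=O)C(CC(=O)c1cc(OCOC)ccc1OCOC)CC/C=C(\CO[Si](C)(C)C(C)(C)C)CC/C=C(\C)CO[Si](C)(C)C(C)(C)C
F6 | step 11 | (2R)-2-[2-(2,5-dihydroxyphenyl)-2-oxoethyl]-6-[(3E)-5-hydroxy-4-methylpent-3-en-1-yl]-2,3,4,7-tetrahydrooxepine-2-carboxylic acid | C/C(=C\CCC1=CCC[C@@](CC(=O)c2cc(O)ccc2O)(C(=O)O)OC1)CO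
F7 | step 11 | ethenyl (2E)-3-(4-hydroxyphenyl)prop-2-enoate | C=COC(=O)/C=C/c1ccc(O)cc1
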